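Ring A (C1 OMe, C2 prenyl, C3 OH, C4 H, C5 OH, C6 CH2CO-aryl) bears oxygen on alternate carbons, and only the oxygen lying between the two carbon substituents is methylated: the imprint of a 3,5-dialkylated triacetic lactone methyl ether. The route therefore rests on cutting the C4–C5 bond of ring A. Hot methoxide unlocks a 2-pyrone and the released methyl ketone condenses onto the new ester, so one operation delivers the benzene ring with all six positions correctly and unambiguously occupied. The precursor is a 4-methoxy-6-methyl-2-pyrone carrying prenyl at C5 and a THP-protected 2-hydroxyethyl chain at C3. Ring B is added afterwards as an aryllithium, and allyl ethers permit an acid-free final unmasking.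

Key step: step 7

Remarks on the chemistry:
- **Side-chain protection.** The side-chain alcohol travels as a THP acetal because the ring transformation needs methoxide well above the boiling point of methanol. A silyl ether would be stripped there, and an alkoxide freed too early could displace the C4 methoxy group of the pyrone.
- **Stereochemistry.** The THP acetal carbon is a stereocentre, so all THP compounds are racemic. This has no bearing on the achiral target.
- **Phenol protection.** The phenols are masked as allyl ethers and not as acid-labile acetals. The target combines a prenyl group ortho to a phenol (chroman formation) with an ortho-hydroxybenzyl ketone (cyclodehydration to a 2-arylbenzofuran), and acid triggers both.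

Step 1
Reactants: 1 acetylacetone; 2 prenyl bromide (1-bromo-3-methylbut-2-ene)
Product: 3 3-(3-methylbut-2-enyl)pentane-2,4-dione
Conditions: K2CO3, acetone, reflux (1 in 1.5-fold excess)
Reagents that add atoms: none
Why: SN2 C-alkylation of the stabilised acetylacetonate with a reactive allylic bromide is routine, attack at the primary carbon keeps the prenyl connectivity, and the excess of 1 holds back double alkylation.

Step 2
Reactants: 3 3-(3-methylbut-2-enyl)pentane-2,4-dione
Product: 5 4-(3-methylbut-2-enyl)-3,5-dioxohexanoic acid, via dilithio dianion 4 (not isolated)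
Conditions: LiN(iPr)2 (2.3 equiv), THF, −78 to 0 °C; CO2 gas, −78 °C; cold 1 M HCl
Reagents that add atoms: carbon dioxide, O=C=O; lithium diisopropylamide, CC(C)[N-]C(C)C.[Li+] (lithium of 4 only)
Why: β-Diketone dianion carboxylation: the second deprotonation takes place at a terminal methyl group, this less stabilised carbanion is the site that captures CO2, and since the two methyl groups of 3 are equivalent only one acid can form.

Step 3
Reactants: 5 4-(3-methylbut-2-enyl)-3,5-dioxohexanoic acid
Product: 6 4-hydroxy-6-methyl-5-(3-methylbut-2-enyl)-2H-pyran-2-one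
Conditions: Ac2O, CH2Cl2, 0 °C to rt; aq NaHCO3 extraction, then citric acid
Reagents that add atoms: none
Why: Enol lactonisation through the mixed anhydride is the classical closure of 3,5-dioxo acids to 4-hydroxy-2-pyrones, and acetic anhydride avoids the strong protic acids that would hydrate or cyclise the prenyl alkene.

Step 4
Reactants: 7 2-(tetrahydro-2H-pyran-2-yloxy)ethanol
Product: 8 (tetrahydro-2H-pyran-2-yloxy)acetaldehyde
Conditions: TEMPO (10 mol %), PhI(OAc)2 (1.1 equiv), CH2Cl2, rt
Reagents that add atoms: none
Why: Oxoammonium-catalysed (TEMPO) alcohol oxidation stops at the aldehyde when water is absent, and the acetic acid released is too weak to open the THP acetal in CH2Cl2.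

Step 5
Reactants: 6 4-hydroxy-6-methyl-5-(3-methylbut-2-enyl)-2H-pyran-2-one; 8 (tetrahydro-2H-pyran-2-yloxy)acetaldehyde
Product: 10 4-hydroxy-6-methyl-5-(3-methylbut-2-enyl)-3-[2-(tetrahydro-2H-pyran-2-yloxy)ethyl]-2H-pyran-2-one, via alkylidene pyrandione 9 (not isolated)
Conditions: L-proline (20 mol %), Hantzsch ester (diethyl 2,6-dimethyl-1,4-dihydropyridine-3,5-dicarboxylate, 1.1 equiv), CH2Cl2, rt
Reagents that add atoms: none
Why: Organocatalytic three-component reductive alkylation (Knoevenagel condensation, then Hantzsch-ester transfer hydrogenation) is established for 4-hydroxy-6-methyl-2-pyrone; C3 is the only nucleophilic carbon of 6 and hydride delivery to 9 should outrun Michael addition of a second pyrone.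

Step 6
Reactants: 10 4-hydroxy-6-methyl-5-(3-methylbut-2-enyl)-3-[2-(tetrahydro-2H-pyran-2-yloxy)ethyl]-2H-pyran-2-one
Product: 11 4-methoxy-6-methyl-5-(3-methylbut-2-enyl)-3-[2-(tetrahydro-2H-pyran-2-yloxy)ethyl]-2H-pyran-2-one
Conditions: Me2SO4 (1.3 equiv), K2CO3, acetone, reflux
Reagents that add atoms: dimethyl sulfate, COS(=O)(=O)OC
Why: O-Alkylation of the pyronate with the hard electrophile dimethyl sulfate under K2CO3 is the standard entry to 4-methoxy-2-pyrones and favours this isomer over the 2-methoxy-4-pyrone, while C-methylation at the substituted C3 would cost the pyrone conjugation and THP and prenyl are inert to base.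

Step 7
Reactants: 11 4-methoxy-6-methyl-5-(3-methylbut-2-enyl)-3-[2-(tetrahydro-2H-pyran-2-yloxy)ethyl]-2H-pyran-2-one
Product: 13 5-methoxy-4-(3-methylbut-2-enyl)-6-[2-(tetrahydro-2H-pyran-2-yloxy)ethyl]benzene-1,3-diol, via open-chain keto ester 12 (not isolated)
Conditions: NaOMe (5 equiv, fresh from Na), dry degassed MeOH, sealed vessel, 160–180 °C; cool, AcOH to pH 6
Reagents that add atoms: sodium methoxide, C[O-].[Na+] (methoxy group of 12 only; it leaves again on ring closure)
Why: Methoxide adds to the lactone carbonyl (pyrone C2), the C2–O1 bond breaks and keto ester 12 results as its enolate, with the ester and acetyl arms held cis on the tetrasubstituted enol-ether double bond that the ring hands down. Proton exchange through the solvent gives a small equilibrium share of the enolate at the terminal methyl carbon, which attacks the ester carbonyl in a 6-(enolendo)-exo-trig Claisen (Dieckmann-type) closure and so forms the C4–C5 bond and ring A. Expulsion of methoxide, enolisation and deprotonation to the resorcinolate make this the one irreversible exit, and no stereocentre is created. The closest known reactions are the conversion of 4-methoxy-6-methyl-2-pyrone into phloroglucinol monomethyl ether by NaOMe in methanol under pressure and the alkoxide closure of 5-oxohexanoates to cyclohexane-1,3-diones. The step needs chemoselectivity among the sites of methoxide attack and among the enolisable positions: exchange at the methoxy-bearing carbon regenerates 11, addition at C6 and relactonisation are reversible, and the internal enolate carbon (old pyrone C5) could only close a strained four-membered ring. The two alkyl groups twist the resting extended dienolate out of conjugation and press the chain ends together, while the THP acetal and the prenyl alkene ignore alkoxide, so the methyl ether is born in its final place at C1, between prenyl (C2) and side chain (C6), and the two new phenols are the only free oxygens.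

Step 8
Reactants: 13 5-methoxy-4-(3-methylbut-2-enyl)-6-[2-(tetrahydro-2H-pyran-2-yloxy)ethyl]benzene-1,3-diol
Product: 14 2-{2-[4,6-bis(allyloxy)-2-methoxy-3-(3-methylbut-2-enyl)phenyl]ethoxy}tetrahydro-2H-pyran
Conditions: allyl bromide (2.5 equiv), K2CO3, DMF, rt, argon
Reagents that add atoms: allyl bromide, C=CCBr
Why: Williamson etherification: carbonate deprotonates only the two phenols, and the polar aprotic medium steers the ambident resorcinolate to O-allylation rather than C4-allylation.

Step 9
Reactants: 14 2-{2-[4,6-bis(allyloxy)-2-methoxy-3-(3-methylbut-2-enyl)phenyl]ethoxy}tetrahydro-2H-pyran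
Product: 15 2-[4,6-bis(allyloxy)-2-methoxy-3-(3-methylbut-2-enyl)phenyl]ethanol
Conditions: PPTS (10 mol %), MeOH, 40 °C
Reagents that add atoms: none
Why: Acid-catalysed transacetalisation to methanol removes the THP group under conditions that leave aryl allyl ethers, the aryl methyl ether and the prenyl alkene untouched, and with both phenols capped no chroman can form.

Step 10
Reactants: 15 2-[4,6-bis(allyloxy)-2-methoxy-3-(3-methylbut-2-enyl)phenyl]ethanol
Product: 16 [4,6-bis(allyloxy)-2-methoxy-3-(3-methylbut-2-enyl)phenyl]acetaldehyde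
Conditions: Dess–Martin periodinane (1.2 equiv), CH2Cl2, 0 °C to rt; used at once
Reagents that add atoms: none
Why: Dess–Martin oxidation turns 2-arylethanols into arylacetaldehydes under nearly neutral conditions without over-oxidation and does not touch the alkenes or the electron-rich ring.

Step 11
Reactants: 17 4-bromoresorcinol
Product: 18 2,4-bis(allyloxy)-1-bromobenzene
Conditions: allyl bromide (2.5 equiv), K2CO3, acetone, reflux
Reagents that add atoms: allyl bromide, C=CCBr
Why: Williamson etherification of both phenols is routine and the aryl bromide is inert to carbonate.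

Step 12
Reactants: 18 2,4-bis(allyloxy)-1-bromobenzene; 16 [4,6-bis(allyloxy)-2-methoxy-3-(3-methylbut-2-enyl)phenyl]acetaldehyde
Product: 20 1-[2,4-bis(allyloxy)phenyl]-2-[4,6-bis(allyloxy)-2-methoxy-3-(3-methylbut-2-enyl)phenyl]ethanol (racemic), via aryllithium 19 (not isolated)
Conditions: 18 (1.3 equiv), n-BuLi (1.3 equiv), THF, −78 °C; then 16, −78 °C; AcOH quench at −78 °C
Reagents that add atoms: n-butyllithium, [Li]CCCC (lithium of 19 only)
Why: Bromine–lithium exchange at −78 °C is faster than any attack of n-BuLi on the allyl ethers, the ortho oxygen stabilises 19, and 1,2-addition to the aldehyde gives 20 as a racemate whose carbinol stereocentre needs no control because step 13 erases it.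

Step 13
Reactants: 20 1-[2,4-bis(allyloxy)phenyl]-2-[4,6-bis(allyloxy)-2-methoxy-3-(3-methylbut-2-enyl)phenyl]ethanol
Product: 21 1-[2,4-bis(allyloxy)phenyl]-2-[4,6-bis(allyloxy)-2-methoxy-3-(3-methylbut-2-enyl)phenyl]ethanone
Conditions: Dess–Martin periodinane (1.3 equiv), CH2Cl2, rt
Reagents that add atoms: none
Why: Dess–Martin oxidation of the secondary benzylic alcohol should give the deoxybenzoin cleanly, removes the only stereocentre and leaves all five alkenes alone.

Step 14
Reactants: 21 1-[2,4-bis(allyloxy)phenyl]-2-[4,6-bis(allyloxy)-2-methoxy-3-(3-methylbut-2-enyl)phenyl]ethanone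
Product: 22 glicophenone
Conditions: Pd(PPh3)4 (8 mol %), morpholine (12 equiv), THF, rt, argon; pH 5 phosphate buffer work-up
Reagents that add atoms: none
Why: Tsuji–Trost type deallylation: zerovalent palladium ionises all four aryl allyl ethers to π-allyl complexes that the excess of morpholine traps irreversibly, while the carbon-bound prenyl group has no leaving group and the non-acidic medium avoids chroman and benzofuran formation.

Compound list
1 | acetylacetone (pentane-2,4-dione) | CC(=O)CC(C)=O | starting material
2 | prenyl bromide (1-bromo-3-methylbut-2-ene) | CC(C)=CCBr | starting material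
3 | 3-(3-methylbut-2-enyl)pentane-2,4-dione | CC(=O)C(CC=C(C)C)C(C)=O | intermediate
4 | dilithio dianion of 3 (deprotonated at C3 and at one terminal methyl group) | [Li+].[Li+].C=C([O-])C(CC=C(C)C)=C(C)[O-] | intermediate
5 | 4-(3-methylbut-2-enyl)-3,5-dioxohexanoic acid (racemic, enolisable) | CC(=O)C(CC=C(C)C)C(=O)CC(=O)O | intermediate
6 | 4-hydroxy-6-methyl-5-(3-methylbut-2-enyl)-2H-pyran-2-one | CC1=C(CC=C(C)C)C(O)=CC(=O)O1 | intermediate
7 | 2-(tetrahydro-2H-pyran-2-yloxy)ethanol (racemic) | OCCOC1CCCCO1 | starting material
8 | (tetrahydro-2H-pyran-2-yloxy)acetaldehyde (racemic) | O=CCOC1CCCCO1 | intermediate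
9 | 6-methyl-5-(3-methylbut-2-enyl)-3-[2-(tetrahydro-2H-pyran-2-yloxy)ethylidene]pyran-2,4-dione (transient, alkene geometry not defined) | CC1=C(CC=C(C)C)C(=O)C(=CCOC2CCCCO2)C(=O)O1 | intermediate
10 | 4-hydroxy-6-methyl-5-(3-methylbut-2-enyl)-3-[2-(tetrahydro-2H-pyran-2-yloxy)ethyl]-2H-pyran-2-one (racemic) | CC1=C(CC=C(C)C)C(O)=C(CCOC2CCCCO2)C(=O)O1 | intermediate
11 | 4-methoxy-6-methyl-5-(3-methylbut-2-enyl)-3-[2-(tetrahydro-2H-pyran-2-yloxy)ethyl]-2H-pyran-2-one (racemic; precursor of the key step) | COC1=C(CCOC2CCCCO2)C(=O)OC(C)=C1CC=C(C)C | intermediate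
12 | methyl (E)-3-methoxy-4-(3-methylbut-2-enyl)-5-oxo-2-[2-(tetrahydro-2H-pyran-2-yloxy)ethyl]hex-2-enoate (ester cis to the C4 chain; C4 and THP centres not controlled) | COC(=O)/C(CCOC1CCCCO1)=C(/OC)C(CC=C(C)C)C(C)=O | intermediate
13 | 5-methoxy-4-(3-methylbut-2-enyl)-6-[2-(tetrahydro-2H-pyran-2-yloxy)ethyl]benzene-1,3-diol (ring A: C1 OMe, C2 prenyl, C3 OH, C4 H, C5 OH, C6 protected hydroxyethyl; racemic at THP) | COc1c(CC=C(C)C)c(O)cc(O)c1CCOC1CCCCO1 | intermediate
14 | 2-{2-[4,6-bis(allyloxy)-2-methoxy-3-(3-methylbut-2-enyl)phenyl]ethoxy}tetrahydro-2H-pyran (racemic) | COc1c(CC=C(C)C)c(OCC=C)cc(OCC=C)c1CCOC1CCCCO1 | intermediate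
15 | 2-[4,6-bis(allyloxy)-2-methoxy-3-(3-methylbut-2-enyl)phenyl]ethanol | COc1c(CC=C(C)C)c(OCC=C)cc(OCC=C)c1CCO | intermediate
16 | [4,6-bis(allyloxy)-2-methoxy-3-(3-methylbut-2-enyl)phenyl]acetaldehyde | COc1c(CC=C(C)C)c(OCC=C)cc(OCC=C)c1CC=O | intermediate
17 | 4-bromoresorcinol (4-bromobenzene-1,3-diol) | Oc1ccc(Br)c(O)c1 | starting material
18 | 2,4-bis(allyloxy)-1-bromobenzene | C=CCOc1ccc(Br)c(OCC=C)c1 | intermediate
19 | 2,4-bis(allyloxy)phenyllithium | [Li]c1ccc(OCC=C)cc1OCC=C | intermediate
20 | 1-[2,4-bis(allyloxy)phenyl]-2-[4,6-bis(allyloxy)-2-methoxy-3-(3-methylbut-2-enyl)phenyl]ethanol (racemic) | COc1c(CC=C(C)C)c(OCC=C)cc(OCC=C)c1CC(O)c1ccc(OCC=C)cc1OCC=C | intermediate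
21 | 1-[2,4-bis(allyloxy)phenyl]-2-[4,6-bis(allyloxy)-2-methoxy-3-(3-methylbut-2-enyl)phenyl]ethanone | COc1c(CC=C(C)C)c(OCC=C)cc(OCC=C)c1CC(=O)c1ccc(OCC=C)cc1OCC=C | intermediate
22 | glicophenone, 1-(2,4-dihydroxyphenyl)-2-[4,6-dihydroxy-2-methoxy-3-(3-methylbut-2-enyl)phenyl]ethanone (achiral) | COc1c(CC=C(C)C)c(O)cc(O)c1CC(=O)c1ccc(O)cc1O | target

Total step count: 14.
Longest linear sequence: 12 steps (1, 2, 3, 5, 6, 7, 8, 9, 10, 12, 13, 14) from acetylacetone.

Steps most likely to fail

**Step 7.**
- What may go wrong:
  - The C3 substituent may slow methoxide addition at the lactone carbonyl.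
  - The extended dienolate may persist as an unreactive resting state.
  - At the temperature needed, SN2 demethylation of the C4 methoxy group could outrun the closure.
  - Saponification and decarboxylation by traces of water could do the same.
- Fallback: it builds ring A on an intact phloroglucinol nucleus, sets out from prenyl bromide 2 and rejoins the route at aldehyde 16.
  - Commercial 2,4,6-trihydroxybenzaldehyde is C-prenylated with 2 (KOH, aqueous MeOH, 0 °C) to 2,4,6-trihydroxy-3-(3-methylbut-2-enyl)benzaldehyde F1.
  - Allyl bromide (2 equiv) with K2CO3 in acetone should alkylate the para hydroxyl and the less hindered ortho hydroxyl. The chelated, prenyl-flanked hydroxyl stays free, giving 4,6-bis(allyloxy)-2-hydroxy-3-(3-methylbut-2-enyl)benzaldehyde F2.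
  - MeI and K2CO3 in DMF then cap the last hydroxyl as 4,6-bis(allyloxy)-2-methoxy-3-(3-methylbut-2-enyl)benzaldehyde F3.
  - Wittig methoxymethylenation (MeOCH2PPh3Cl, KOtBu, THF) gives the enol ether 1,5-bis(allyloxy)-3-methoxy-2-(2-methoxyvinyl)-4-(3-methylbut-2-enyl)benzene F4.
  - 1 M HCl in THF at rt hydrolyses F4 to 16.
  - This path trades the built-in regiocontrol of the pyrone for selectivity in C-prenylation and in hydroxyl differentiation.

**Step 12.**
- What may go wrong: proton transfer from the acidic arylacetaldehyde to the basic aryllithium, and self-aldol condensation of the aldehyde, may compete with 1,2-addition.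
- Fallback: it raises the oxidation level first, sets out from 16 and rejoins at ketone 21, so that 20 and step 13 are skipped.
  - Pinnick oxidation (NaClO2, NaH2PO4, large excess of 2-methylbut-2-ene, t-BuOH/H2O) gives [4,6-bis(allyloxy)-2-methoxy-3-(3-methylbut-2-enyl)phenyl]acetic acid F5.
  - 1,1'-Carbonyldiimidazole followed by MeNHOMe·HCl gives the storable Weinreb amide 2-[4,6-bis(allyloxy)-2-methoxy-3-(3-methylbut-2-enyl)phenyl]-N-methoxy-N-methylacetamide F6.
  - Addition of aryllithium 19 (from 18, as in step 12) at −78 °C gives 21 through the chelated tetrahedral intermediate, which blocks a second addition.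

**Step 3.**
- What may go wrong: loss of CO2 from the β-keto acid before or during activation, and acetyl transfer to the product, may erode the lactonisation.
- Fallback: it avoids the free acid altogether, sets out from prenyl bromide 2 and rejoins at pyrone 6.
  - The dianion of methyl acetoacetate (LiN(iPr)2, 2.1 equiv, THF, 0 °C) is alkylated at its γ-carbon with 2 to methyl 7-methyl-3-oxooct-6-enoate F7.
  - A second dianion formation and γ-acylation with N-methoxy-N-methylacetamide gives methyl 4-(3-methylbut-2-enyl)-3,5-dioxohexanoate F8.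
  - DBU in toluene at reflux closes F8 to 6 by base-induced enol lactonisation.

Further compounds
F1 | step 7 | 2,4,6-trihydroxy-3-(3-methylbut-2-enyl)benzaldehyde | O=Cc1c(O)cc(O)c(CC=C(C)C)c1O
F2 | step 7 | 4,6-bis(allyloxy)-2-hydroxy-3-(3-methylbut-2-enyl)benzaldehyde | O=Cc1c(OCC=C)cc(OCC=C)c(CC=C(C)C)c1O
F3 | step 7 | 4,6-bis(allyloxy)-2-methoxy-3-(3-methylbut-2-enyl)benzaldehyde | O=Cc1c(OCC=C)cc(OCC=C)c(CC=C(C)C)c1OC
F4 | step 7 | 1,5-bis(allyloxy)-3-methoxy-2-(2-methoxyvinyl)-4-(3-methylbut-2-enyl)benzene (E/Z mixture) | COC=Cc1c(OCC=C)cc(OCC=C)c(CC=C(C)C)c1OC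
F5 | step 12 | [4,6-bis(allyloxy)-2-methoxy-3-(3-methylbut-2-enyl)phenyl]acetic acid | COc1c(CC=C(C)C)c(OCC=C)cc(OCC=C)c1CC(=O)O
F6 | step 12 | 2-[4,6-bis(allyloxy)-2-methoxy-3-(3-methylbut-2-enyl)phenyl]-N-methoxy-N-methylacetamide | COc1c(CC=C(C)C)c(OCC=C)cc(OCC=C)c1CC(=O)N(C)OC
F7 | step 3 | methyl 7-methyl-3-oxooct-6-enoate | COC(=O)CC(=O)CCC=C(C)C
F8 | step 3 | methyl 4-(3-methylbut-2-enyl)-3,5-dioxohexanoate (racemic, enolisable) | COC(=O)CC(=O)C(CC=C(C)C)C(C)=O
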